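**Retrosynthetic overview**
1. Feature: the fifteen core carbons (seven-membered ring C1, C5–C10; five-membered ring C1–C5; methyls on C1 and C8; isopropyl on C4) form one unbroken head-to-tail farnesyl chain. It lacks only the bonds C10–C1 and C5–C4, and the tertiary 4β-OH sits on the carbon that holds the charge after these closures and one hydride shift.
2. Disconnections, backwards: C6–O aryl ester (vanillate, last), then 8α-carbinol/9,10-alkene to 8α,9α-epoxide to 8,9-alkene, then 6α-OH to C–H, then both rings at once to farnesyl diphosphate.
3. Ring order: one enzymatic cationic cascade closes the seven-membered ring (C10–C1) just ahead of the five-membered ring (C5–C4) and ends with water at C4.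
4. All later steps adjust oxidation level on the seven-membered ring and are steered by the 6α-hydroxyl.

Key step: step 3

Remark: daucane numbering is used and β is the face of the C1 methyl group. Farnesyl C1–C11 become daucane C10, C9, C8, C7, C6, C5, C1, C2, C3, C4, C11. Diphosphates are drawn as free acids, although 3 is handled as its ammonium salt.

**Step 1**
Reactants: 1 (2E,6E)-farnesol
Product: 2 (2E,6E)-farnesyl chloride
Conditions: NCS, Me2S, CH2Cl2, −30 °C to 0 °C
Reagents that add atoms: N-chlorosuccinimide, O=C1CCC(=O)N1Cl
Why: Corey–Kim chlorination, in which chloride displaces the alkoxysulfonium group at the primary carbon under cold, neutral conditions, so neither allylic transposition nor E/Z scrambling is expected.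

**Step 2**
Reactants: 2 (2E,6E)-farnesyl chloride
Product: 3 (2E,6E)-farnesyl diphosphate
Conditions: (Bu4N)3HP2O7 (2 equiv), MeCN, rt; then Dowex AG 50W-X8 (NH4+ form), aq NH4HCO3/i-PrOH; cellulose chromatography
Reagents that add atoms: tris(tetrabutylammonium) hydrogen diphosphate, CCCC[N+](CCCC)(CCCC)CCCC.CCCC[N+](CCCC)(CCCC)CCCC.CCCC[N+](CCCC)(CCCC)CCCC.OP(=O)([O-])OP(=O)([O-])[O-]
Why: SN2 displacement of a primary allylic chloride by the organic-soluble diphosphate anion leaves both E-alkenes untouched, and ion exchange should give a water-soluble salt fit for the enzyme.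

**Step 3**
Reactants: 3 (2E,6E)-farnesyl diphosphate
Product: 5 dauc-8-en-4β-ol, via enzyme-bound nerolidyl diphosphate 4 (not isolated)
Conditions: engineered class 1 sesquiterpene synthase (evolved from a daucane-forming parent, purified), MgCl2 (10 mM), HEPES pH 7.5, dithiothreitol, 10% glycerol, pentane overlay, 30 °C
Reagents that add atoms: water, O
Why: Proposed new method: the MgCl2-loaded enzyme ionises 3, returns diphosphate to C8 to give the tertiary allylic ester 4, lets the C8–C9 bond rotate and ionises again, so that a cisoid allyl cation forms whose terminus C10 is attacked by the C1=C5 alkene through C1 while the C4=C11 alkene bonds through C4 to the charge growing at C5; a 1,2-hydride shift from C4 to C11 then places the charge on C4, where a bound water adds and loses a proton. The closest known reaction type is the cyclisation of 3 by wild-type daucane-forming class 1 synthases, which pass through the same cations and end with water at C11 or, after one more hydride shift, at C5, together with the known re-routing of water capture in sesquiterpene synthases by point mutation; ending at C4 has not been shown, so the variant must be evolved from such a parent by moving the bound water over C4. The seven-membered ring closes 7-endo-trig on the C1=C5 alkene in the anti-Markovnikov sense, which is viable only because the five-membered ring closes 5-exo-trig (Markovnikov, charge to tertiary C11) in the same asynchronous event. C1 is controlled by the alkene face that the folded chain presents to C10 inside the chiral pocket, C5 is tied to C1 by anti addition of C10 and C4 across the E-alkene, which can only give the trans fusion (1β-CH3, 5α-H), and C4 is controlled by the position of the water over the β face of the planar cation. The step needs closure of C10 onto C1 rather than onto C5 (six-membered ring) or C4 (ten-membered ring), a single enantiomeric fold, and water capture at C4 in preference to capture at C11, a further hydride shift or proton loss; the substrate secures only the trans fusion through its 6E geometry and the cis ring alkene through the cisoid cation, and everything else rests on the protein.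

**Step 4**
Reactants: 5 dauc-8-en-4β-ol
Product: 6 dauc-8-ene-4β,6α-diol (jaeschkeanadiol)
Conditions: engineered self-sufficient P450 monooxygenase, NADP+ (cat.), D-glucose, glucose dehydrogenase, air, KH2PO4/K2HPO4 buffer pH 8.0, 2% DMSO, 25 °C
Reagents that add atoms: dioxygen, O=O
Why: Proposed new method: the iron-oxo oxidant abstracts the 6α hydrogen and returns hydroxyl to the same face (hydrogen abstraction and oxygen rebound, retention), so C6 is set by how the pocket holds 5, with the 4β-hydroxyl as a hydrogen-bond anchor; the closest known reaction type is the site- and face-selective hydroxylation of unactivated ring CH2 groups of sesquiterpenes by plant P450s and evolved bacterial P450 variants, but no enzyme is known for C6 of a daucane, and the pocket must override the weaker allylic C–H bonds at C7, C10 and C14 and epoxidation of the 8,9-alkene.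

**Step 5**
Reactants: 6 dauc-8-ene-4β,6α-diol
Product: 7 8α,9α-epoxydaucane-4β,6α-diol
Conditions: VO(acac)2 (5 mol %), t-BuOOH (decane), CH2Cl2, 0 °C to rt
Reagents that add atoms: tert-butyl hydroperoxide, CC(C)(C)OO
Why: Hydroxyl-directed vanadium-catalysed epoxidation, in which the homoallylic 6α-alcohol binds the vanadium alkylperoxide and delivers oxygen to the α face of the 8,9-alkene (also the face away from the 1β-methyl), setting C8 and C9, while the 4β-alcohol is too remote to compete.

**Step 6**
Reactants: 7 8α,9α-epoxydaucane-4β,6α-diol
Product: 8 9β-(phenylselanyl)daucane-4β,6α,8α-triol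
Conditions: PhSeSePh, NaBH4, EtOH, rt to reflux
Reagents that add atoms: diphenyl diselenide, c1ccc(cc1)[Se][Se]c1ccccc1
Why: SN2 opening of a trisubstituted epoxide by the soft selenolate occurs at the secondary carbon C9 with inversion (β attack), leaving the C8–O bond and thus the 8α-carbinol configuration untouched.

**Step 7**
Reactants: 8 9β-(phenylselanyl)daucane-4β,6α,8α-triol
Product: 10 dauc-9-ene-4β,6α,8α-triol, via selenoxide 9 (not isolated)
Conditions: 30% aq H2O2 (excess), pyridine, THF, 0 °C to rt
Reagents that add atoms: none
Why: Selenide oxidation and selenoxide syn elimination, in which C8 carries no hydrogen, so only 10β-H can be removed and the alkene can form only between C9 and C10 without disturbing C8, while excess oxidant takes the selenenic acid on so that it does not add back.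

**Step 8**
Reactants: 11 vanillic acid
Product: 13 4-(tert-butyldimethylsilyloxy)-3-methoxybenzoic acid, via bis-silyl derivative 12 (not isolated)
Conditions: TBSCl (2.5 equiv), imidazole, DMF, rt; then AcOH–THF–H2O, rt
Reagents that add atoms: tert-butyldimethylsilyl chloride, CC(C)(C)[Si](C)(C)Cl
Why: Silylation of phenol and acid followed by hydrolysis of the much more labile silyl ester should leave the aryl silyl ether, which tolerates mild acid.

**Step 9**
Reactants: 10 dauc-9-ene-4β,6α,8α-triol; 13 4-(tert-butyldimethylsilyloxy)-3-methoxybenzoic acid
Product: 14 6-O-[4-(tert-butyldimethylsilyloxy)-3-methoxybenzoyl]dauc-9-ene-4β,6α,8α-triol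
Conditions: DCC, DMAP, CH2Cl2, rt to 40 °C
Reagents that add atoms: none
Why: Steglich esterification, in which the acylpyridinium ion should reach only the secondary 6α-alcohol because the 4β- and 8α-alcohols are tertiary, and the C6–O bond is not broken, so C6 keeps its configuration.

**Step 10**
Reactants: 14 silyl-protected ester
Product: 15 target, 6α-vanilloyloxydauc-9-ene-4β,8α-diol
Conditions: TBAF, AcOH, THF, 0 °C
Reagents that add atoms: none
Why: Fluoride-mediated desilylation cleaves the aryl silyl ether rapidly, and the acetic acid buffer protonates the phenoxide, so the hindered aryl ester and the acid-sensitive tertiary allylic alcohol should stay intact.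

**Compound list**
1 | (2E,6E)-farnesol | CC(C)=CCC/C(C)=C/CC/C(C)=C/CO | starting material
2 | (2E,6E)-farnesyl chloride | CC(C)=CCC/C(C)=C/CC/C(C)=C/CCl | intermediate
3 | (2E,6E)-farnesyl diphosphate (handled as ammonium salt) | CC(C)=CCC/C(C)=C/CC/C(C)=C/COP(=O)(O)OP(=O)(O)O | intermediate
4 | (6E)-nerolidyl diphosphate, enzyme-bound; the carbinol carbon is fixed by the enzyme and erased on re-ionisation, so it is left open | CC(C)=CCC/C(C)=C/CCC(C)(C=C)OP(=O)(O)OP(=O)(O)O | intermediate
5 | (1R,4R,5R)-dauc-8-en-4β-ol; trans-fused, 1β-CH3, 5α-H, 4β-OH, 4α-isopropyl | C1CC(C)=CC[C@@]2(C)CC[C@@](O)(C(C)C)[C@H]12 | intermediate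
6 | (1R,4R,5S,6S)-dauc-8-ene-4β,6α-diol (jaeschkeanadiol) | O[C@H]1CC(C)=CC[C@@]2(C)CC[C@@](O)(C(C)C)[C@H]12 | intermediate
7 | (8R,9S)-8α,9α-epoxydaucane-4β,6α-diol | O[C@H]1C[C@@]2(C)O[C@H]2C[C@@]3(C)CC[C@@](O)(C(C)C)[C@H]13 | intermediate
8 | (8R,9R)-9β-(phenylselanyl)daucane-4β,6α,8α-triol | O[C@H]1C[C@@](C)(O)[C@H]([Se]c2ccccc2)C[C@@]3(C)CC[C@@](O)(C(C)C)[C@H]13 | intermediate
9 | selenoxide of 8 (both configurations at selenium) | O[C@H]1C[C@@](C)(O)[C@H]([Se](=O)c2ccccc2)C[C@@]3(C)CC[C@@](O)(C(C)C)[C@H]13 | intermediate
10 | (1R,4R,5S,6S,8R)-dauc-9-ene-4β,6α,8α-triol | O[C@H]1C[C@@](C)(O)C=C[C@@]2(C)CC[C@@](O)(C(C)C)[C@H]12 | intermediate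
11 | vanillic acid | COc1cc(C(=O)O)ccc1O | starting material
12 | tert-butyldimethylsilyl 4-(tert-butyldimethylsilyloxy)-3-methoxybenzoate | COc1cc(C(=O)O[Si](C)(C)C(C)(C)C)ccc1O[Si](C)(C)C(C)(C)C | intermediate
13 | 4-(tert-butyldimethylsilyloxy)-3-methoxybenzoic acid | COc1cc(C(=O)O)ccc1O[Si](C)(C)C(C)(C)C | intermediate
14 | 6-O-[4-(tert-butyldimethylsilyloxy)-3-methoxybenzoyl]dauc-9-ene-4β,6α,8α-triol | COc1cc(C(=O)O[C@H]2C[C@@](C)(O)C=C[C@@]3(C)CC[C@@](O)(C(C)C)[C@H]23)ccc1O[Si](C)(C)C(C)(C)C | intermediate
15 | (1R,4R,5S,6S,8R)-6α-(4-hydroxy-3-methoxybenzoyloxy)dauc-9-ene-4β,8α-diol | COc1cc(C(=O)O[C@H]2C[C@@](C)(O)C=C[C@@]3(C)CC[C@@](O)(C(C)C)[C@H]23)ccc1O | target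

**Totals**
Total step count: 10. Longest linear sequence: 9 (steps 1–7, 9, 10).

**Steps most likely to fail**

Step 3. The cascade may end at the wrong station (water at C11, a further hydride shift to C5, or proton loss), or no variant may capture water at C4 at a useful rate.
- The fallback sets out from 3 and comes back at 5. It places the C4 oxygen by carbonyl addition instead of by the enzyme.
- Compound 3 is cyclised with a characterised wild-type daucane synthase that quenches the isopropyl cation with water. An enzyme of the 1β-methyl series is required. The product is dauc-8-en-11-ol F1.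
- Dehydration (SOCl2, pyridine, 0 °C) and removal of the isopropenyl isomer on AgNO3-impregnated silica should give dauca-4(11),8-diene F2.
- One equivalent of mCPBA (NaHCO3, CH2Cl2, low temperature) should take the more electron-rich tetrasubstituted alkene to 4α,11-epoxydauc-8-ene F3.
- H5IO6 in aqueous THF cleaves the epoxide to 11,12,13-trinordauc-8-en-4-one F4.
- The non-basic organocerium reagent from i-PrMgCl and CeCl3 (THF, −78 °C) should add anti to the angular methyl without epimerising C5, giving 5.

Step 4. Oxidation may go to the wrong site (allylic hydroxylation at C7, C10 or C14, or epoxidation of the alkene), or turnover may be too low.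
- The fallback gives up the de novo core. It draws on none of the numbered compounds and comes back at 6.
- It sets out from purchased ferutinin F5, the 6-O-(4-hydroxybenzoate) of 6 isolated from Ferula species.
- Saponification (KOH, MeOH–H2O, reflux) should release 6, which then enters step 5.

Step 6. Opening of the epoxide may be slow, because the β approach to C9 lies under the 1β-methyl group, and transannular attack by the 4β-hydroxyl may compete.
- The fallback sets out from 6, comes back at 10 and replaces steps 5–7 by a Schenck ene reaction.
- Singlet oxygen (O2, tetraphenylporphyrin, visible light, CH2Cl2, 0 °C) attacks the open α face, which also carries the hydrogen-bonding 6α-hydroxyl, and removes 10α-H to give 8α-hydroperoxydauc-9-ene-4β,6α-diol F6.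
- Regioisomeric ene products must be removed by chromatography.
- PPh3 then reduces the O–O bond to give 10.

**Further compounds**
F1 | step 3 | dauc-8-en-11-ol (1β-CH3, 4β-H, 5α-H) | C1CC(C)=CC[C@@]2(C)CC[C@@H](C(C)(C)O)[C@H]12
F2 | step 3 | dauca-4(11),8-diene | C1CC(C)=CC[C@@]2(C)CCC(=C(C)C)[C@H]12
F3 | step 3 | 4α,11-epoxydauc-8-ene | C1CC(C)=CC[C@@]2(C)CC[C@@]3(OC3(C)C)[C@H]12
F4 | step 3 | 11,12,13-trinordauc-8-en-4-one | C1CC(C)=CC[C@@]2(C)CCC(=O)[C@H]12
F5 | step 4 | ferutinin | O=C(O[C@H]1CC(C)=CC[C@@]2(C)CC[C@@](O)(C(C)C)[C@H]12)c1ccc(O)cc1
F6 | step 6 | 8α-hydroperoxydauc-9-ene-4β,6α-diol | O[C@H]1C[C@@](C)(OO)C=C[C@@]2(C)CC[C@@](O)(C(C)C)[C@H]12
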